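**Plan**
- Ring numbering used throughout: cyclohexane C1 (CO2H), C2 (side chain), C3 (CMe2), C4–C6 (CH2); chromene numbered as usual.
- Retrosynthesis: cut chromene C3=C4 (ring-closing metathesis) and the aryl O–C2 bond (Pd-catalysed asymmetric allylic etherification), which removes the arene as atranol; trace the allyl unit back to a methyl ketone; then cut the cyclohexane at C3–C4 and C5–C6, which excises C4–C5 as phenyl vinyl sulfone and leaves the ring-opened skeleton of (R)-limonene.
- Enabling feature: C3 and C6 are 1,4-related across C2–C1. C3 is the Markovnikov radical site of an isopropenyl group (its second methyl arrives as H•), and C6 is the β-carbon of an α-methylene ester on C1. A two-carbon radical acceptor/carbanion donor can therefore bridge them.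
- Forward order: limonene ring opened → α-methylene ester → cyclohexane by the annulation → sulfone removed → side chain extended to the (E)-allylic carbonate → tertiary aryl ether → pyran ring by metathesis → epimerisation and saponification.
- Stereochemistry: ring C2 is C4 of (R)-limonene and is never touched; C1 is set last by thermodynamic equilibration to the trans ester; chromene C2 is set by catalyst control in the allylic etherification.

Key step: step 5

Assumption 1: the trans (1S,2R) ester, with both ring substituents equatorial, is taken to be the more stable C1 epimer, so C1 is carried as a mixture until step 14.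
Assumption 2: the (R,R)-DACH-phenyl Trost ligand is taken to give the (R)-ether from the (E)-carbonate; if the sense is the reverse, the (S,S)-ligand is used.

**Route**

Step 1
Reactants: 1 (R)-(+)-limonene
Product: 3 (3R)-6-oxo-3-(prop-1-en-2-yl)heptanal, via limonene 1,2-ozonide 2 (not isolated)
Conditions: O3 (1.0 equiv), CH2Cl2, −78 °C; then Me2S, −78 °C → rt
Reagents that add atoms: ozone, O=[O+][O-]
Why: Ozonolysis with reductive work-up; ozone should add faster to the trisubstituted ring alkene than to the 1,1-disubstituted isopropenyl group, and the limonene stereocentre is not involved.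

Step 2
Reactants: 3 (3R)-6-oxo-3-(prop-1-en-2-yl)heptanal
Product: 4 (3S)-4-methyl-2-methylidene-3-(3-oxobutyl)pent-4-enal
Conditions: 37% aq. CH2O, pyrrolidine (10 mol%), propionic acid (10 mol%), i-PrOH, 45 °C
Reagents that add atoms: formaldehyde, C=O
Why: Organocatalytic α-methylenation of an aldehyde (enamine Mannich reaction with formaldehyde, then amine elimination); the aldehyde forms the enamine far faster than the ketone, and the stereocentre is untouched (the descriptor changes only through CIP priorities).

Step 3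
Reactants: 4 (3S)-4-methyl-2-methylidene-3-(3-oxobutyl)pent-4-enal
Product: 5 (3S)-4-methyl-2-methylidene-3-(3-oxobutyl)pent-4-enoic acid
Conditions: NaClO2, NaH2PO4, 2-methyl-2-butene, t-BuOH/H2O, 0 °C → rt
Reagents that add atoms: sodium chlorite, [Na+].[O-]Cl=O
Why: Pinnick oxidation converts enals to acrylic acids without touching the ketone or alkenes, the hypochlorite being trapped by the scavenger alkene.

Step 4
Reactants: 5 (3S)-4-methyl-2-methylidene-3-(3-oxobutyl)pent-4-enoic acid
Product: 6 methyl (3S)-4-methyl-2-methylidene-3-(3-oxobutyl)pent-4-enoate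
Conditions: TMSCHN2, toluene/MeOH (4:1), 0 °C
Reagents that add atoms: (trimethylsilyl)diazomethane, C[Si](C)(C)C=[N+]=[N-]
Why: Neutral methyl esterification with a diazoalkane, chosen because no base is present that could deprotonate the doubly allylic C3–H.

Step 5
Reactants: 6 methyl (3S)-4-methyl-2-methylidene-3-(3-oxobutyl)pent-4-enoate; 7 phenyl vinyl sulfone
Product: 8 methyl (2R)-3,3-dimethyl-2-(3-oxobutyl)-5-(phenylsulfonyl)cyclohexane-1-carboxylate (C1/C5 diastereomers)
Conditions: Fe(acac)3 (0.5 equiv), PhSiH2(Oi-Pr) (2 equiv), 7 (3 equiv), THF/i-PrOH (20:1), 0.02 M, 40 °C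
Reagents that add atoms: none
Why: Proposed new method: an iron hydride formed from Fe(acac)3 and the silane should transfer H• to the terminal CH2 of the isopropenyl group, which creates the second methyl and a tertiary radical at the future C3; this radical adds to the β-carbon of excess 7 (Giese addition, bond C3–C4), and the α-sulfonyl radical, or the sulfonyl carbanion formed from it by Fe(II) reduction, then attacks the terminal CH2 of the α-substituted acrylate (bond C5–C6), after which the ester-stabilised radical or enolate is reduced and protonated. The closest known reaction types are the Fe(acac)3/silane reductive olefin cross-coupling with vinyl sulfones and hydrogen-atom-transfer-initiated radical–polar crossover annulations in which a Giese adduct is trapped by a pendant carbonyl group. The single ring closes in the 6-endo-trig mode, the Michael-type mode; 5-exo attack would have to form a bond at the fully substituted α-carbon and would leave an unstabilised primary centre. C2 is not touched and keeps the configuration derived from limonene, while C1 (set by protonation) and C5 (sulfonyl carbon) form without control, which is harmless because C5 loses its substituent in step 6 and C1 is equilibrated in step 14. The step needs hydrogen-atom transfer to the 1,1-dialkyl alkene in preference to the acrylate, which the donor/acceptor distinction of the parent cross-coupling should provide. It also needs capture by 7 before any reaction with an acrylate, which the excess of 7, the high dilution and the impossibility of a three- or four-membered closure onto the molecule's own acrylate should secure.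

Step 6
Reactants: 8 methyl (2R)-3,3-dimethyl-2-(3-oxobutyl)-5-(phenylsulfonyl)cyclohexane-1-carboxylate
Product: 9 methyl (2R)-3,3-dimethyl-2-(3-oxobutyl)cyclohexane-1-carboxylate (C1 epimers)
Conditions: 6% Na(Hg), Na2HPO4, MeOH/THF, −20 °C
Reagents that add atoms: none
Why: Reductive desulfonylation (electron transfer to the aryl sulfone, C–S cleavage, protonation) under buffered low-temperature conditions, which are the ones used to cleave β-keto sulfones to ketones and should therefore spare the ketone and the ester.

Step 7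
Reactants: 9 methyl (2R)-3,3-dimethyl-2-(3-oxobutyl)cyclohexane-1-carboxylate
Product: 10 methyl (2R)-2-[(3E)-5-tert-butoxy-3-methyl-5-oxopent-3-en-1-yl]-3,3-dimethylcyclohexane-1-carboxylate (C1 epimers)
Conditions: (EtO)2P(O)CH2CO2t-Bu, NaH, THF, 0 → 50 °C; minor Z isomer removed by chromatography
Reagents that add atoms: tert-butyl diethylphosphonoacetate, CCOP(=O)(OCC)CC(=O)OC(C)(C)C
Why: Horner–Wadsworth–Emmons olefination of the methyl ketone, which should favour the E enoate (ester trans to the larger chain); the tert-butyl ester is chosen so that it can be distinguished from the ring methyl ester.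

Step 8
Reactants: 10 methyl (2R)-2-[(3E)-5-tert-butoxy-3-methyl-5-oxopent-3-en-1-yl]-3,3-dimethylcyclohexane-1-carboxylate
Product: 11 methyl (2R)-2-[(3E)-4-carboxy-3-methylbut-3-en-1-yl]-3,3-dimethylcyclohexane-1-carboxylate (C1 epimers)
Conditions: TFA/CH2Cl2 (1:4), 0 °C → rt
Reagents that add atoms: none
Why: Acidolysis of the tert-butyl ester with loss of isobutene; the methyl ester and the deactivated conjugated alkene should be stable, and no acid-sensitive group is present yet.

Step 9
Reactants: 11 methyl (2R)-2-[(3E)-4-carboxy-3-methylbut-3-en-1-yl]-3,3-dimethylcyclohexane-1-carboxylate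
Product: 13 methyl (2R)-2-[(3E)-5-hydroxy-3-methylpent-3-en-1-yl]-3,3-dimethylcyclohexane-1-carboxylate (C1 epimers), via mixed carbonic anhydride 12 (not isolated)
Conditions: ClCO2Et, Et3N, THF, −10 °C; then NaBH4, MeOH, 0 °C
Reagents that add atoms: none
Why: Reduction of a carboxylic acid through its mixed carbonic anhydride with borohydride, which gives the allylic alcohol (1,2-reduction of a β,β-disubstituted system) and does not reduce the methyl ester.

Step 10
Reactants: 13 methyl (2R)-2-[(3E)-5-hydroxy-3-methylpent-3-en-1-yl]-3,3-dimethylcyclohexane-1-carboxylate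
Product: 14 methyl (2R)-2-{(3E)-5-[(methoxycarbonyl)oxy]-3-methylpent-3-en-1-yl}-3,3-dimethylcyclohexane-1-carboxylate (C1 epimers)
Conditions: ClCO2Me, pyridine, DMAP (cat.), CH2Cl2, 0 °C
Reagents that add atoms: methyl chloroformate, COC(=O)Cl
Why: Acylation of the primary allylic alcohol to the carbonate, the leaving group for the palladium step.

Step 11
Reactants: 14 methyl (2R)-2-{(3E)-5-[(methoxycarbonyl)oxy]-3-methylpent-3-en-1-yl}-3,3-dimethylcyclohexane-1-carboxylate; 15 atranol (2,6-dihydroxy-4-methylbenzaldehyde)
Product: 16 methyl (2R)-2-[(3R)-3-(2-formyl-3-hydroxy-5-methylphenoxy)-3-methylpent-4-en-1-yl]-3,3-dimethylcyclohexane-1-carboxylate (C1 epimers)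
Conditions: Pd2(dba)3·CHCl3 (2.5 mol%), (R,R)-DACH-phenyl Trost ligand (7.5 mol%), 15 (2.5 equiv), CH2Cl2, 0 °C → rt
Reagents that add atoms: none
Why: Tsuji–Trost asymmetric allylic O-alkylation of a phenol: Pd(0) ionises the geometrically pure (E)-carbonate and the phenoxide should attack the more substituted allyl terminus inside the chiral pocket, so the tertiary ether centre is set by the ligand (catalyst control, the ring stereocentres being remote); the two hydroxyl groups of 15 are equivalent and its excess limits double alkylation.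

Step 12
Reactants: 16 methyl (2R)-2-[(3R)-3-(2-formyl-3-hydroxy-5-methylphenoxy)-3-methylpent-4-en-1-yl]-3,3-dimethylcyclohexane-1-carboxylate
Product: 17 methyl (2R)-2-[(3R)-3-(2-ethenyl-3-hydroxy-5-methylphenoxy)-3-methylpent-4-en-1-yl]-3,3-dimethylcyclohexane-1-carboxylate (C1 epimers)
Conditions: Ph3PCH3Br (3.5 equiv), NaHMDS (3.4 equiv), THF, 0 °C → rt
Reagents that add atoms: methyltriphenylphosphonium bromide, C[P+](c1ccccc1)(c1ccccc1)c1ccccc1.[Br-]
Why: Wittig methylenation of the salicylaldehyde, with excess ylide to allow for the phenol; the quaternary ether centre has no acidic hydrogen and is not affected.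

Step 13
Reactants: 17 methyl (2R)-2-[(3R)-3-(2-ethenyl-3-hydroxy-5-methylphenoxy)-3-methylpent-4-en-1-yl]-3,3-dimethylcyclohexane-1-carboxylate
Product: 18 methyl (2R)-2-{2-[(2R)-5-hydroxy-2,7-dimethyl-2H-chromen-2-yl]ethyl}-3,3-dimethylcyclohexane-1-carboxylate (C1 epimers)
Conditions: Grubbs II (5 mol%), CH2Cl2 (0.005 M), 40 °C
Reagents that add atoms: none
Why: Ring-closing metathesis of the styrene with the vinyl group on the quaternary carbon closes the 2H-pyran ring with loss of ethylene, and the C–O stereocentre is carried over unchanged as chromene C2.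

Step 14
Reactants: 18 methyl (2R)-2-{2-[(2R)-5-hydroxy-2,7-dimethyl-2H-chromen-2-yl]ethyl}-3,3-dimethylcyclohexane-1-carboxylate
Product: 20 (1S,2R)-2-{2-[(2R)-5-hydroxy-2,7-dimethyl-2H-chromen-2-yl]ethyl}-3,3-dimethylcyclohexane-1-carboxylic acid, via trans methyl ester 19 (not isolated)
Conditions: NaOMe, MeOH, 65 °C; then aq. NaOH, 65 °C; then 1 M HCl to pH 4, 0 °C
Reagents that add atoms: sodium hydroxide, [Na+].[OH-]
Why: Methoxide should equilibrate the ester α-centre through its enolate towards the trans-diequatorial (1S,2R) ester (thermodynamic control, no transesterification in methanol) and hydroxide then saponifies it; the chromene is inert to base, and the acid is liberated cold at pH 4 to spare the acid-sensitive chromene.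

**Compound list**
1 | (R)-(+)-limonene | CC1=CC[C@@H](CC1)C(C)=C | starting material
2 | limonene 1,2-ozonide (1,2,4-trioxolane at the ring alkene) | CC12CC[C@@H](C(C)=C)CC(OO1)O2 | intermediate (not isolated)
3 | (3R)-6-oxo-3-(prop-1-en-2-yl)heptanal | CC(=O)CC[C@H](CC=O)C(C)=C | intermediate
4 | (3S)-4-methyl-2-methylidene-3-(3-oxobutyl)pent-4-enal | CC(=O)CC[C@H](C(=C)C=O)C(C)=C | intermediate
5 | (3S)-4-methyl-2-methylidene-3-(3-oxobutyl)pent-4-enoic acid | CC(=O)CC[C@H](C(=C)C(=O)O)C(C)=C | intermediate
6 | methyl (3S)-4-methyl-2-methylidene-3-(3-oxobutyl)pent-4-enoate | CC(=O)CC[C@H](C(=C)C(=O)OC)C(C)=C | intermediate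
7 | phenyl vinyl sulfone | C=CS(=O)(=O)c1ccccc1 | starting material
8 | methyl (2R)-3,3-dimethyl-2-(3-oxobutyl)-5-(phenylsulfonyl)cyclohexane-1-carboxylate (C1/C5 diastereomers) | CC(=O)CC[C@@H]1C(C(=O)OC)CC(S(=O)(=O)c2ccccc2)CC1(C)C | intermediate
9 | methyl (2R)-3,3-dimethyl-2-(3-oxobutyl)cyclohexane-1-carboxylate (C1 epimers) | CC(=O)CC[C@@H]1C(C(=O)OC)CCCC1(C)C | intermediate
10 | methyl (2R)-2-[(3E)-5-tert-butoxy-3-methyl-5-oxopent-3-en-1-yl]-3,3-dimethylcyclohexane-1-carboxylate (C1 epimers) | CC(C)(C)OC(=O)/C=C(\C)CC[C@@H]1C(C(=O)OC)CCCC1(C)C | intermediate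
11 | methyl (2R)-2-[(3E)-4-carboxy-3-methylbut-3-en-1-yl]-3,3-dimethylcyclohexane-1-carboxylate (C1 epimers) | OC(=O)/C=C(\C)CC[C@@H]1C(C(=O)OC)CCCC1(C)C | intermediate
12 | mixed ethyl carbonic anhydride of 11 | CCOC(=O)OC(=O)/C=C(\C)CC[C@@H]1C(C(=O)OC)CCCC1(C)C | intermediate (not isolated)
13 | methyl (2R)-2-[(3E)-5-hydroxy-3-methylpent-3-en-1-yl]-3,3-dimethylcyclohexane-1-carboxylate (C1 epimers) | OC/C=C(\C)CC[C@@H]1C(C(=O)OC)CCCC1(C)C | intermediate
14 | methyl (2R)-2-{(3E)-5-[(methoxycarbonyl)oxy]-3-methylpent-3-en-1-yl}-3,3-dimethylcyclohexane-1-carboxylate (C1 epimers) | COC(=O)OC/C=C(\C)CC[C@@H]1C(C(=O)OC)CCCC1(C)C | intermediate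
15 | atranol (2,6-dihydroxy-4-methylbenzaldehyde) | Cc1cc(O)c(C=O)c(O)c1 | starting material
16 | methyl (2R)-2-[(3R)-3-(2-formyl-3-hydroxy-5-methylphenoxy)-3-methylpent-4-en-1-yl]-3,3-dimethylcyclohexane-1-carboxylate (C1 epimers) | Cc1cc(O)c(C=O)c(c1)O[C@](C)(CC[C@@H]1C(C(=O)OC)CCCC1(C)C)C=C | intermediate
17 | methyl (2R)-2-[(3R)-3-(2-ethenyl-3-hydroxy-5-methylphenoxy)-3-methylpent-4-en-1-yl]-3,3-dimethylcyclohexane-1-carboxylate (C1 epimers) | Cc1cc(O)c(C=C)c(c1)O[C@](C)(CC[C@@H]1C(C(=O)OC)CCCC1(C)C)C=C | intermediate
18 | methyl (2R)-2-{2-[(2R)-5-hydroxy-2,7-dimethyl-2H-chromen-2-yl]ethyl}-3,3-dimethylcyclohexane-1-carboxylate (C1 epimers) | Cc1cc(O)c2c(c1)O[C@](C)(CC[C@@H]1C(C(=O)OC)CCCC1(C)C)C=C2 | intermediate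
19 | methyl (1S,2R)-2-{2-[(2R)-5-hydroxy-2,7-dimethyl-2H-chromen-2-yl]ethyl}-3,3-dimethylcyclohexane-1-carboxylate | Cc1cc(O)c2c(c1)O[C@](C)(CC[C@@H]1[C@@H](C(=O)OC)CCCC1(C)C)C=C2 | intermediate (not isolated)
20 | (1S,2R)-2-{2-[(2R)-5-hydroxy-2,7-dimethyl-2H-chromen-2-yl]ethyl}-3,3-dimethylcyclohexane-1-carboxylic acid | Cc1cc(O)c2c(c1)O[C@](C)(CC[C@@H]1[C@@H](C(=O)O)CCCC1(C)C)C=C2 | target

**Step count and risks**
Total steps: 14. Longest linear sequence: 14 steps (1 → 20); 7 and 15 enter as commercial compounds.

Step 5 (Proposed new method). The α-sulfonyl intermediate may be reduced and protonated before it closes the ring, and part of the hydrogen-atom transfer may go to the acrylate. The fallback sets out from 6 and uses three known reaction types, with a two-carbon unit that closes the ring under neutral conditions. Reductive olefin coupling of 6 with acrolein (Fe(acac)3, PhSiH3, EtOH/ethylene glycol) should give methyl (3S)-4,4-dimethyl-2-methylidene-7-oxo-3-(3-oxobutyl)heptanoate F1. Enamine catalysis (pyrrolidine, AcOH) should then close the ring by intramolecular Michael addition of the aldehyde α-carbon to the acrylate CH2, giving methyl (2R)-5-formyl-3,3-dimethyl-2-(3-oxobutyl)cyclohexane-1-carboxylate F2. Decarbonylation with stoichiometric RhCl(PPh3)3 in hot toluene removes the formyl group, and the route is rejoined at 9.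

Step 11. The phenoxide may attack the less substituted allyl terminus, the facial discrimination at a centre that differs only in methyl versus a primary chain may be poor, or the tertiary aryl ether may re-ionise and drift to the linear isomer. The fallback sets out from 13 and builds the C–O stereocentre before the arene is attached. Sharpless asymmetric epoxidation (Ti(Oi-Pr)4, D-(−)-diethyl tartrate, t-BuOOH, −20 °C) should give methyl (2R)-2-{2-[(2R,3R)-3-(hydroxymethyl)-2-methyloxiran-2-yl]ethyl}-3,3-dimethylcyclohexane-1-carboxylate F3. I2, PPh3 and imidazole give methyl (2R)-2-{2-[(2R,3S)-3-(iodomethyl)-2-methyloxiran-2-yl]ethyl}-3,3-dimethylcyclohexane-1-carboxylate F4. Zinc dust in ethanol opens F4 reductively, with the tertiary C–O bond kept, to methyl (2R)-2-[(3R)-3-hydroxy-3-methylpent-4-en-1-yl]-3,3-dimethylcyclohexane-1-carboxylate F5. Its potassium alkoxide (KHMDS, THF) displaces one fluoride of 2,6-difluoro-4-methylbenzaldehyde (SNAr) to give methyl (2R)-2-[(3R)-3-(3-fluoro-2-formyl-5-methylphenoxy)-3-methylpent-4-en-1-yl]-3,3-dimethylcyclohexane-1-carboxylate F6. Exchange of the second fluoride for hydroxyl with 2-(methylsulfonyl)ethanol and NaH in DMF rejoins the route at 16.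

Step 2. The amine catalyst may promote intramolecular aldol condensation of the keto aldehyde, and dienamine formation at the doubly allylic position of the product may erode the only chiral-pool stereocentre. The fallback sets out from 3 and introduces the methylene group at the ester stage with the ketone masked. Pinnick oxidation gives (3R)-6-oxo-3-(prop-1-en-2-yl)heptanoic acid F7. TMSCHN2 gives methyl (3R)-6-oxo-3-(prop-1-en-2-yl)heptanoate F8. Ethylene glycol and PPTS give methyl (3R)-5-(2-methyl-1,3-dioxolan-2-yl)-3-(prop-1-en-2-yl)pentanoate F9. LDA at −78 °C followed by Eschenmoser's salt gives methyl (3R)-2-[(dimethylamino)methyl]-5-(2-methyl-1,3-dioxolan-2-yl)-3-(prop-1-en-2-yl)pentanoate F10. Quaternisation with MeI and elimination with aqueous NaHCO3 give methyl (3S)-2-methylidene-5-(2-methyl-1,3-dioxolan-2-yl)-3-(prop-1-en-2-yl)pentanoate F11. PPTS in wet acetone removes the ketal, and the route is rejoined at 6.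

**Further compounds**
F1 | step 5 | methyl (3S)-4,4-dimethyl-2-methylidene-7-oxo-3-(3-oxobutyl)heptanoate | CC(=O)CC[C@H](C(=C)C(=O)OC)C(C)(C)CCC=O
F2 | step 5 | methyl (2R)-5-formyl-3,3-dimethyl-2-(3-oxobutyl)cyclohexane-1-carboxylate (C1/C5 diastereomers) | CC(=O)CC[C@@H]1C(C(=O)OC)CC(C=O)CC1(C)C
F3 | step 11 | methyl (2R)-2-{2-[(2R,3R)-3-(hydroxymethyl)-2-methyloxiran-2-yl]ethyl}-3,3-dimethylcyclohexane-1-carboxylate (C1 epimers) | OC[C@H]1O[C@]1(C)CC[C@@H]2C(C(=O)OC)CCCC2(C)C
F4 | step 11 | methyl (2R)-2-{2-[(2R,3S)-3-(iodomethyl)-2-methyloxiran-2-yl]ethyl}-3,3-dimethylcyclohexane-1-carboxylate (C1 epimers) | IC[C@H]1O[C@]1(C)CC[C@@H]2C(C(=O)OC)CCCC2(C)C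
F5 | step 11 | methyl (2R)-2-[(3R)-3-hydroxy-3-methylpent-4-en-1-yl]-3,3-dimethylcyclohexane-1-carboxylate (C1 epimers) | C=C[C@](C)(O)CC[C@@H]1C(C(=O)OC)CCCC1(C)C
F6 | step 11 | methyl (2R)-2-[(3R)-3-(3-fluoro-2-formyl-5-methylphenoxy)-3-methylpent-4-en-1-yl]-3,3-dimethylcyclohexane-1-carboxylate (C1 epimers) | Cc1cc(F)c(C=O)c(c1)O[C@](C)(CC[C@@H]1C(C(=O)OC)CCCC1(C)C)C=C
F7 | step 2 | (3R)-6-oxo-3-(prop-1-en-2-yl)heptanoic acid | CC(=O)CC[C@H](CC(=O)O)C(C)=C
F8 | step 2 | methyl (3R)-6-oxo-3-(prop-1-en-2-yl)heptanoate | CC(=O)CC[C@H](CC(=O)OC)C(C)=C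
F9 | step 2 | methyl (3R)-5-(2-methyl-1,3-dioxolan-2-yl)-3-(prop-1-en-2-yl)pentanoate | CC1(CC[C@H](CC(=O)OC)C(C)=C)OCCO1
F10 | step 2 | methyl (3R)-2-[(dimethylamino)methyl]-5-(2-methyl-1,3-dioxolan-2-yl)-3-(prop-1-en-2-yl)pentanoate (C2 epimers) | CC1(CC[C@H](C(CN(C)C)C(=O)OC)C(C)=C)OCCO1
F11 | step 2 | methyl (3S)-2-methylidene-5-(2-methyl-1,3-dioxolan-2-yl)-3-(prop-1-en-2-yl)pentanoate | CC1(CC[C@H](C(=C)C(=O)OC)C(C)=C)OCCO1
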